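Ring B (C5–C10, drimane numbering) carries the exocyclic C8=C12 methylene next to the C7 methylene. This 3-methylenecyclohexane pattern is cut at C6–C7 as a type-two carbonyl-ene reaction between a C6 aldehyde on C5 of ring A and an isopropenyl group (C7=C8–C12) on C9. One Lewis-acid step closes ring B, forms C6–C7 and places the C8=C12 alkene; the surplus C6 hydroxyl is then removed. The precursor, a trans-2,2,6-trimethylcyclohexanecarbaldehyde carrying the silyloxymethyl/isopropenyl-substituted C9 on C10, comes from β-cyclocitral by anionic oxy-Cope rearrangement of an (S)-dienol, which sets C9 and C10. The dihydroxycinnamate is attached last by Horner–Wadsworth–Emmons olefination.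

Key step: step 5

Numbering: atom labels C1–C12 follow drimane numbering throughout; C11 is the oxygenated carbon on C9 and C12 the methylene carbon on C8.

Assumption: in step 1 the sense of induction of the chiral phosphoric acid is taken to be the same as with aryl and alkenyl aldehydes; if the hindered enal reverses it, the antipodal catalyst is used.

Step 1
Reactants: 1 β-cyclocitral; 2 allenylboronic acid pinacol ester
Product: 3 (S)-1-(2,6,6-trimethylcyclohex-1-en-1-yl)but-3-yn-1-ol
Conditions: 2 (1.5 equiv), (S)-3,3′-bis(2,4,6-triisopropylphenyl)-1,1′-binaphthyl-2,2′-diyl hydrogen phosphate [(S)-TRIP] (5 mol %), 4 Å molecular sieves, toluene, 0 → 25 °C; then H2O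
Reagents that add atoms: none
Why: Chiral-phosphoric-acid-catalysed allenylboration (asymmetric propargylation), in which the acid activates the boronate in a closed six-membered transition state and the catalyst pocket directs transfer of the propargyl group to the Si face of the aldehyde, setting the (S)-carbinol centre at C6 that later steers the oxy-Cope rearrangement.

Step 2
Reactants: 3 (S)-1-(2,6,6-trimethylcyclohex-1-en-1-yl)but-3-yn-1-ol
Product: 5 (2E,5S)-3-methyl-5-(2,6,6-trimethylcyclohex-1-en-1-yl)pent-2-ene-1,5-diol, via alkenyldimethylalane 4 (not isolated)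
Conditions: AlMe3 (3.5 equiv), Cp2ZrCl2 (0.3 equiv), CH2Cl2, 0 → 25 °C; then n-BuLi, (CH2O)n, THF, −78 → 25 °C; aq. NH4Cl
Reagents that add atoms: trimethylaluminium, C[Al](C)C; formaldehyde (as paraformaldehyde), C=O
Why: Zirconium-catalysed methylalumination adds methyl and aluminium syn across the terminal alkyne with methyl on the internal carbon, and the derived alkenylaluminate captures formaldehyde with retention, so the E-trisubstituted alkene (C12 methyl cis to C11) is fixed by the mechanism while the carbinol centre is untouched.

Step 3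
Reactants: 5 (2E,5S)-3-methyl-5-(2,6,6-trimethylcyclohex-1-en-1-yl)pent-2-ene-1,5-diol
Product: 6 (1S,3E)-5-(tert-butyldimethylsilyloxy)-3-methyl-1-(2,6,6-trimethylcyclohex-1-en-1-yl)pent-3-en-1-ol
Conditions: TBSCl (1.05 equiv), imidazole, CH2Cl2, −20 → 0 °C
Reagents that add atoms: tert-butyldimethylsilyl chloride (TBSCl), CC(C)(C)[Si](C)(C)Cl
Why: Silyl ether formation discriminates on steric grounds, the primary allylic hydroxyl reacting while the secondary carbinol next to the trimethylcyclohexenyl ring stays free.

Step 4
Reactants: 6 (1S,3E)-5-(tert-butyldimethylsilyloxy)-3-methyl-1-(2,6,6-trimethylcyclohex-1-en-1-yl)pent-3-en-1-ol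
Product: 8 (1S,6R)-6-[(2S)-1-(tert-butyldimethylsilyloxy)-3-methylbut-3-en-2-yl]-2,2,6-trimethylcyclohexane-1-carbaldehyde (5α-H, 9α-H, 10β-CH3), via potassium enolate 7 (not isolated)
Conditions: KH (1.3 equiv), 18-crown-6 (1.3 equiv), THF, 0 → 25 °C; then cannulation into AcOH/THF, −78 °C
Reagents that add atoms: none
Why: Anionic oxy-Cope rearrangement through a chair that is a template of ring B, with the alkoxide oxygen equatorial (the axial alternative clashes with the C10 methyl, which is cis on the ring alkene and therefore axial) and the E-alkene placing C11 equatorial, so that C10 and C9 are set together from the (S)-carbinol; the enolate is then protonated kinetically and axially on the α-face, opposite the two syn-axial β-methyl groups on C4 and C10, which sets H-5 trans to the C10 methyl.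

Step 5
Reactants: 8 (1S,6R)-6-[(2S)-1-(tert-butyldimethylsilyloxy)-3-methylbut-3-en-2-yl]-2,2,6-trimethylcyclohexane-1-carbaldehyde
Product: 9 6β-hydroxyalbicanyl tert-butyldimethylsilyl ether (11-O-TBS drim-8(12)-ene-6β,11-diol; 5α-H, 9α-H, 10β-CH3)
Conditions: Me2AlCl (2 equiv), CH2Cl2, −78 → 0 °C; aq. NaHCO3
Reagents that add atoms: none
Why: Me2AlCl binds the C6 aldehyde, the terminal carbon C7 of the isopropenyl group bonds to C6 and a hydrogen of the C12 methyl passes to oxygen in a concerted, polarised six-centre array, which is the type-two intramolecular carbonyl-ene reaction known to give 3-methylenecyclohexanols with this Lewis acid. Ring B closes in the 6-exo-trig mode at the carbonyl, the alkene reacting in the endocyclic (type-two) sense through a chair in which the C5–C6 and C10–C9 bonds stay equatorial on ring A, so the trans relationship of C5 and C10 from step 4 becomes the trans ring fusion. The new C6 stereocentre is set by this bicyclic transition state: the aluminium-bound oxygen has to be axial to reach the C12 hydrogen, so the hydroxyl should come out 6β, syn to the C10 methyl, and because C6 is deoxygenated in step 7 a 6α-epimer would converge on the same compound. The selectivity required is hydrogen transfer from C12 and not proton loss from C9 or C7, and it is secured by geometry, since only a methyl hydrogen can reach the oxygen within the six-membered array, and by the reagent, whose adduct loses methane to an aluminium alkoxide so that no proton acid remains to move the alkene into the ring. The bulky silyl ether on C11 is too weak a Lewis base to compete for the aluminium, and the hindered aldehyde α-centre C5 does not epimerise at these temperatures.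

Step 6
Reactants: 9 6β-hydroxyalbicanyl tert-butyldimethylsilyl ether
Product: 11 O-(11-tert-butyldimethylsilyloxydrim-8(12)-en-6β-yl) S-methyl dithiocarbonate, via potassium xanthate 10 (not isolated)
Conditions: KH, THF, 0 → 25 °C; CS2; then MeI
Reagents that add atoms: carbon disulfide, S=C=S; iodomethane, CI
Why: Xanthate formation, in which the potassium alkoxide of the hindered axial alcohol adds to the small linear electrophile CS2 and the dithiocarbonate salt is S-methylated without change at any stereocentre.

Step 7
Reactants: 11 O-(11-tert-butyldimethylsilyloxydrim-8(12)-en-6β-yl) S-methyl dithiocarbonate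
Product: 12 albicanyl tert-butyldimethylsilyl ether
Conditions: Bu3SnH (3 equiv, 0.3 M), AIBN (cat.), toluene, 90 °C
Reagents that add atoms: none
Why: Barton–McCombie deoxygenation, in which the stannyl radical adds to the thiocarbonyl sulfur, the C6–O bond fragments to a secondary radical and concentrated tin hydride reduces it faster than the homoallylic radical can rearrange, removing the C6 centre and leaving C5, C9 and C10 untouched.

Step 8
Reactants: 12 albicanyl tert-butyldimethylsilyl ether
Product: 13 (+)-albicanol, (5S,9S,10S)-drim-8(12)-en-11-ol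
Conditions: Bu4NF, THF, 25 °C
Reagents that add atoms: none
Why: Fluoride-induced desilylation driven by the strong Si–F bond frees the primary C11 alcohol under non-acidic conditions to which the exocyclic alkene is inert.

Step 9
Reactants: 13 (+)-albicanol; 14 diethylphosphonoacetic acid
Product: 15 albicanyl 2-(diethoxyphosphoryl)acetate
Conditions: DCC, DMAP (cat.), CH2Cl2, 0 → 25 °C
Reagents that add atoms: none
Why: Steglich esterification, in which the acylpyridinium of the small phosphonoacetic acid acylates the β-branched primary alcohol readily.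

Step 10
Reactants: 16 2,4-dihydroxybenzaldehyde
Product: 17 2,4-bis(triisopropylsilyloxy)benzaldehyde
Conditions: TIPSCl (2.4 equiv), imidazole, DMAP (cat.), DMF, 25 °C
Reagents that add atoms: triisopropylsilyl chloride (TIPSCl), CC(C)[Si](Cl)(C(C)C)C(C)C
Why: Standard silylation of both phenols, the triisopropylsilyl group being chosen because it resists base and O-to-O migration in the following olefination.

Step 11
Reactants: 15 albicanyl 2-(diethoxyphosphoryl)acetate; 17 2,4-bis(triisopropylsilyloxy)benzaldehyde
Product: 18 albicanyl (E)-3-[2,4-bis(triisopropylsilyloxy)phenyl]prop-2-enoate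
Conditions: NaH, THF, 0 °C; then 17, 0 → 25 °C
Reagents that add atoms: none
Why: Horner–Wadsworth–Emmons olefination, in which the stabilised phosphonate anion adds to the aryl aldehyde and the oxaphosphetane collapses under thermodynamic control to the E-cinnamate.

Step 12
Reactants: 18 albicanyl (E)-3-[2,4-bis(triisopropylsilyloxy)phenyl]prop-2-enoate
Product: 19 albicanyl (E)-2,4-dihydroxycinnamate (CNP0233491.2), (5S,9S,10S)
Conditions: Bu4NF (2.2 equiv), AcOH (2.5 equiv), THF, 0 °C, exclusion of light
Reagents that add atoms: none
Why: Fluoride cleaves the two aryl silyl ethers quickly at 0 °C while the acetic acid buffer keeps the phenols protonated, so the ester, the E-alkene and the exocyclic methylene should survive, and light is excluded because E-to-Z isomerisation would open the way to lactonisation to the coumarin.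

Compound list
1 | β-cyclocitral (2,6,6-trimethylcyclohex-1-ene-1-carbaldehyde) | CC1=C(C=O)C(C)(C)CCC1 | starting material
2 | allenylboronic acid pinacol ester | C=C=CB1OC(C)(C)C(C)(C)O1 | starting material
3 | (S)-1-(2,6,6-trimethylcyclohex-1-en-1-yl)but-3-yn-1-ol | O[C@@H](CC#C)C1=C(C)CCCC1(C)C | intermediate
4 | alkenyldimethylalane: dimethylaluminium alkoxide of (1S,3E)-4-(dimethylalumanyl)-3-methyl-1-(2,6,6-trimethylcyclohex-1-en-1-yl)but-3-en-1-ol | C[Al](C)O[C@@H](C/C(C)=C/[Al](C)C)C1=C(C)CCCC1(C)C | intermediate
5 | (2E,5S)-3-methyl-5-(2,6,6-trimethylcyclohex-1-en-1-yl)pent-2-ene-1,5-diol | O[C@@H](C/C(C)=C/CO)C1=C(C)CCCC1(C)C | intermediate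
6 | (1S,3E)-5-(tert-butyldimethylsilyloxy)-3-methyl-1-(2,6,6-trimethylcyclohex-1-en-1-yl)pent-3-en-1-ol | O[C@@H](C/C(C)=C/CO[Si](C)(C)C(C)(C)C)C1=C(C)CCCC1(C)C | intermediate
7 | potassium enolate of 8 (enolate oxygen cis to C4) | [K+].[O-]/C=C1\C(C)(C)CCC[C@]1(C)[C@@H](CO[Si](C)(C)C(C)(C)C)C(C)=C | intermediate
8 | (1S,6R)-6-[(2S)-1-(tert-butyldimethylsilyloxy)-3-methylbut-3-en-2-yl]-2,2,6-trimethylcyclohexane-1-carbaldehyde | O=C[C@H]1C(C)(C)CCC[C@]1(C)[C@@H](CO[Si](C)(C)C(C)(C)C)C(C)=C | intermediate
9 | 6β-hydroxyalbicanyl tert-butyldimethylsilyl ether | C=C1C[C@@H](O)[C@H]2C(C)(C)CCC[C@]2(C)[C@H]1CO[Si](C)(C)C(C)(C)C | intermediate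
10 | potassium O-(11-tert-butyldimethylsilyloxydrim-8(12)-en-6β-yl) dithiocarbonate | C=C1C[C@@H](OC(=S)[S-])[C@H]2C(C)(C)CCC[C@]2(C)[C@H]1CO[Si](C)(C)C(C)(C)C.[K+] | intermediate
11 | O-(11-tert-butyldimethylsilyloxydrim-8(12)-en-6β-yl) S-methyl dithiocarbonate | C=C1C[C@@H](OC(=S)SC)[C@H]2C(C)(C)CCC[C@]2(C)[C@H]1CO[Si](C)(C)C(C)(C)C | intermediate
12 | albicanyl tert-butyldimethylsilyl ether | C=C1CC[C@H]2C(C)(C)CCC[C@]2(C)[C@H]1CO[Si](C)(C)C(C)(C)C | intermediate
13 | (+)-albicanol, (5S,9S,10S)-drim-8(12)-en-11-ol | C=C1CC[C@H]2C(C)(C)CCC[C@]2(C)[C@H]1CO | intermediate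
14 | diethylphosphonoacetic acid | OC(=O)CP(=O)(OCC)OCC | starting material
15 | albicanyl 2-(diethoxyphosphoryl)acetate | C=C1CC[C@H]2C(C)(C)CCC[C@]2(C)[C@H]1COC(=O)CP(=O)(OCC)OCC | intermediate
16 | 2,4-dihydroxybenzaldehyde | O=Cc1ccc(O)cc1O | starting material
17 | 2,4-bis(triisopropylsilyloxy)benzaldehyde | O=Cc1ccc(O[Si](C(C)C)(C(C)C)C(C)C)cc1O[Si](C(C)C)(C(C)C)C(C)C | intermediate
18 | albicanyl (E)-3-[2,4-bis(triisopropylsilyloxy)phenyl]prop-2-enoate | C=C1CC[C@H]2C(C)(C)CCC[C@]2(C)[C@H]1COC(=O)/C=C/c1ccc(O[Si](C(C)C)(C(C)C)C(C)C)cc1O[Si](C(C)C)(C(C)C)C(C)C | intermediate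
19 | albicanyl (E)-2,4-dihydroxycinnamate, (5S,9S,10S) | C=C1CC[C@H]2C(C)(C)CCC[C@]2(C)[C@H]1COC(=O)/C=C/c1ccc(O)cc1O | target

Total step count: 12. Longest linear sequence: 11 steps (steps 1–9, 11 and 12, from 1 to 19); step 10 is a one-step side branch.

Steps most likely to fail

Step 5. The oxygen has to take the axial position between the C4 and C10 methyl groups; if that slows the concerted hydrogen transfer, the reaction may go stepwise, with proton loss from C7 or C9 (alkene moving into ring B) or chloride capture at C8. The fallback sets out from 8 and replaces the ene reaction by an allylmetal addition. Ene-type allylic chlorination of the isopropenyl group (Ca(OCl)2, solid CO2, CH2Cl2/H2O, 0 °C) should give the 2-(chloromethyl)allyl aldehyde F1. CrCl2 in THF at 25 °C should convert it into the allylchromium species F2, which adds to the aldehyde through its γ-carbon (intramolecular Nozaki–Hiyama allylation). This closes ring B with the exocyclic alkene fixed by allyl transposition and comes back to the route at 9. Should the ring close to the 6α-epimer F3 instead, that alcohol is converted into its S-methyl xanthate F4 and reduced with Bu3SnH as in steps 6 and 7, coming back at 12.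

Step 4. The naked potassium alkoxide may fragment by retro-allylation (or give the formal 1,3-shift), part of the material may pass through the oxygen-axial chair and erode the enantiomeric purity at C9 and C10, or the enolate may be protonated on the β-face. The fallback sets out from 6 and uses a neutral rearrangement with a separate protonation. Silylation (TMSCl, Et3N, CH2Cl2) gives the trimethylsilyl ether F5. Thermal siloxy-Cope rearrangement (o-dichlorobenzene, about 230 °C, sealed base-washed tube) should give the silyl enol ether F6 through the same chair with no alkoxide present to fragment. MeLi in THF at 0 °C then frees the crown-free lithium enolate F7, which is protonated at −78 °C with AcOH and comes back to the route at 8.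

Step 1. Addition to the doubly α-substituted, fully substituted enal may be slow and poorly face-selective. The fallback sets out from 6 of insufficient enantiomeric purity (the material carried through steps 2 and 3) and sets the carbinol centre by reagent-controlled reduction instead. Dess–Martin oxidation (NaHCO3, CH2Cl2, 0 °C) gives the β,γ-unsaturated ketone F8. Corey–Bakshi–Shibata reduction with (R)-2-methyl-CBS-oxazaborolidine and catecholborane (toluene, −78 °C) should place hydride so that the bulky cyclohexenyl group acts as the large substituent and give the (S)-alcohol, coming back to the route at 6.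

Further compounds
F1 | step 5 | (1S,6R)-6-[(2R)-1-(tert-butyldimethylsilyloxy)-3-(chloromethyl)but-3-en-2-yl]-2,2,6-trimethylcyclohexane-1-carbaldehyde | O=C[C@H]1C(C)(C)CCC[C@]1(C)[C@@H](CO[Si](C)(C)C(C)(C)C)C(CCl)=C
F2 | step 5 | allylchromium dichloride derived from F1 | O=C[C@H]1C(C)(C)CCC[C@]1(C)[C@@H](CO[Si](C)(C)C(C)(C)C)C(C[Cr](Cl)Cl)=C
F3 | step 5 | 6α-hydroxyalbicanyl tert-butyldimethylsilyl ether | C=C1C[C@H](O)[C@H]2C(C)(C)CCC[C@]2(C)[C@H]1CO[Si](C)(C)C(C)(C)C
F4 | step 5 | O-(11-tert-butyldimethylsilyloxydrim-8(12)-en-6α-yl) S-methyl dithiocarbonate | C=C1C[C@H](OC(=S)SC)[C@H]2C(C)(C)CCC[C@]2(C)[C@H]1CO[Si](C)(C)C(C)(C)C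
F5 | step 4 | trimethylsilyl ether of 6 | C[Si](C)(C)O[C@@H](C/C(C)=C/CO[Si](C)(C)C(C)(C)C)C1=C(C)CCCC1(C)C
F6 | step 4 | trimethylsilyl enol ether of 8 | C[Si](C)(C)O/C=C1\C(C)(C)CCC[C@]1(C)[C@@H](CO[Si](C)(C)C(C)(C)C)C(C)=C
F7 | step 4 | lithium enolate of 8 | [Li+].[O-]/C=C1\C(C)(C)CCC[C@]1(C)[C@@H](CO[Si](C)(C)C(C)(C)C)C(C)=C
F8 | step 1 | (3E)-5-(tert-butyldimethylsilyloxy)-3-methyl-1-(2,6,6-trimethylcyclohex-1-en-1-yl)pent-3-en-1-one | O=C(C/C(C)=C/CO[Si](C)(C)C(C)(C)C)C1=C(C)CCCC1(C)C
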